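## Retrosynthetic overview

1. Target ⇐ singlet-oxygen ene reaction (C7–OOH, Δ11) of the 3-O-angeloyl-4-O-acetyl 7(11)-en-8-one ⇐ stepwise acylation of the 3α,4α-diol ⇐ α-face OsO4 dihydroxylation of a Δ3,7(11)-dien-8-one.
2. Isopropylidene ⇐ aldol/dehydration with acetone on a trans-fused Δ3-octalin-8-one ⇐ Birch reduction and enol-triflate hydrogenolysis of a 4-en-3-one whose C8 carbonyl is carried as its dimethyl ketal.
3. Key step: ring B (cyclohexanone ketal) ⇐ oxidative one-carbon ring expansion of a methylidene-hydrindenone, by 1,2-shift of the quaternary ring carbon onto the exocyclic CH2.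
4. Methylidene-hydrindenone ⇐ Wittig ⇐ (S)-4,7a-dimethyl Hajos–Parrish-type enedione ⇐ 2-methylcyclopentane-1,3-dione + ethyl vinyl ketone (amino-acid-mediated Robinson annulation).
5. Ring order: cyclopentane (bought) → ring A (annulation) → ring B (the cyclopentane enlarged to a cyclohexane); acetone and angelic acid supply the side chain and the ester.

Assumption: decalins are numbered as eudesmanes (C3/C4 oxygenated, C5/C10 ring fusion, C7 side-chain carbon, C8 ketone; target = 3R,4S,5R,7S,10R), hydrindanes as indenes (C7a quaternary), and the target SMILES is taken as the absolute configuration.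

## Route

Step 1
Reactants: 1 2-methylcyclopentane-1,3-dione; 2 ethyl vinyl ketone (pent-1-en-3-one)
Product: 4 (7aS)-4,7a-dimethyl-2,3,7,7a-tetrahydro-1H-indene-1,5(6H)-dione, via triketone 3 (not isolated)
Conditions: 2 (1.3 equiv), Et3N (5 mol%), DMF, 25 °C; then L-phenylalanine (1.0 equiv), (1S)-camphor-10-sulfonic acid (0.55 equiv), 30 → 70 °C; recrystallise to ≥99% ee
Reagents that add atoms: none
Why: Michael addition followed by the Hajos–Parrish–Eder–Sauer–Wiechert enamine aldol condensation (asymmetric Robinson annulation), in which the L-amino acid differentiates the two enantiotopic ring carbonyls and sets the quaternary centre C7a as S (the later C10).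

Step 2
Reactants: 4 (7aS)-4,7a-dimethyl-2,3,7,7a-tetrahydro-1H-indene-1,5(6H)-dione
Product: 5 (7aR)-4,7a-dimethyl-1-methylidene-1,2,3,6,7,7a-hexahydro-5H-inden-5-one
Conditions: Ph3PCH3Br (1.5 equiv), KOtBu (1.4 equiv), THF, 0 → 25 °C; aq. NH4Cl
Reagents that add atoms: methyltriphenylphosphonium bromide C[P+](c1ccccc1)(c1ccccc1)c1ccccc1.[Br-]
Why: Wittig methylenation is chemoselective for the strained, more electrophilic cyclopentanone carbonyl, because the α-methyl enone carbonyl is less electrophilic and is reversibly masked as its dienolate by excess ylide; C7a cannot epimerise (the descriptor changes only by priority).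

Step 3
Reactants: 5 (7aR)-4,7a-dimethyl-1-methylidene-1,2,3,6,7,7a-hexahydro-5H-inden-5-one
Product: 6 (4aR)-6,6-dimethoxy-1,4a-dimethyl-4,4a,5,6,7,8-hexahydronaphthalen-2(3H)-one
Conditions: PhI(OH)OTs (1.1 equiv), anhydrous MeOH, 3 Å MS, −20 → 20 °C; Et3N quench
Reagents that add atoms: methanol CO
Why: Proposed new method: the electrophilic trivalent-iodine reagent adds to the exocyclic CH2 with Markovnikov capture of MeOH at C1; the neopentylic C–I(Ph)OTs bond cannot be displaced by MeOH, so PhI leaves with a concerted 1,2-shift of the anti-periplanar, more electron-rich quaternary carbon C7a (tertiary-alkyl migratory aptitude, retention at C7a, enone alkene too electron-poor to compete) and the oxocarbenium ion is trapped by MeOH as the dimethyl ketal, which forms the C9–C10 bond and ring B; the closest known reaction type is the Tl(NO3)3- or PhI(OH)OTs-mediated oxidative semipinacol ring expansion of methylenecycloalkanes and aryl-substituted exocyclic alkenes (Wittig–ring-expansion sequence), not yet shown for migration of an all-carbon quaternary centre in an unactivated methylenecyclopentane with ketal termination.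

Step 4
Reactants: 6 (4aR)-6,6-dimethoxy-1,4a-dimethyl-4,4a,5,6,7,8-hexahydronaphthalen-2(3H)-one
Product: 8 (4aR,8aR)-6,6-dimethoxy-1,4a-dimethyl-3,4,4a,5,6,7,8,8a-octahydronaphthalen-2-yl trifluoromethanesulfonate, via lithium enolate 7 (not isolated)
Conditions: Li (2.5 equiv), NH3(l)/THF, t-BuOH (1.0 equiv), −78 °C; isoprene; evaporate NH3; then PhNTf2 (1.3 equiv), THF, 0 → 25 °C
Reagents that add atoms: N-phenylbis(trifluoromethanesulfonimide) O=S(=O)(N(c1ccccc1)S(=O)(=O)C(F)(F)F)C(F)(F)F
Why: Birch-type dissolving-metal reduction of the enone protonates C5 axially to give the trans-decalin (5α-H, anti to the 10β-methyl, C5 = R), and the regiospecific Δ3-enolate is trapped as its enol triflate; the dimethyl ketal is inert.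

Step 5
Reactants: 8 (4aR,8aR)-6,6-dimethoxy-1,4a-dimethyl-3,4,4a,5,6,7,8,8a-octahydronaphthalen-2-yl trifluoromethanesulfonate
Product: 10 (4aR,8aR)-5,8a-dimethyl-3,4,4a,7,8,8a-hexahydronaphthalen-2(1H)-one, via alkene ketal 9 (not isolated)
Conditions: Pd(OAc)2 (5 mol%), PPh3 (10 mol%), HCO2H (2.5 equiv), n-Bu3N (3.5 equiv), DMF, 60 °C; then 1 M HCl, THF, 25 °C
Reagents that add atoms: water O
Why: Palladium-catalysed formate hydrogenolysis of the enol triflate (oxidative addition to zerovalent palladium, formate-to-hydride exchange, reductive elimination) gives the Δ3 alkene without touching a stereocentre, and the acidic work-up hydrolyses the dimethyl ketal to the C8 ketone.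

Step 6
Reactants: 10 (4aR,8aR)-5,8a-dimethyl-3,4,4a,7,8,8a-hexahydronaphthalen-2(1H)-one; 11 acetone
Product: 13 (3R,4aR,8aR)-3-(2-hydroxypropan-2-yl)-5,8a-dimethyl-3,4,4a,7,8,8a-hexahydronaphthalen-2(1H)-one, via lithium enolate 12 (not isolated)
Conditions: LiN(iPr)2 (1.1 equiv), THF, −78 °C; ZnCl2 (1.1 equiv); acetone (3 equiv), −78 → −40 °C; aq. NH4Cl
Reagents that add atoms: none
Why: Kinetic deprotonation occurs at C7 (C9 is neopentylic beside the quaternary C10) and the zinc aldolate resists retro-aldol cleavage in this crossed aldol addition; the C7 configuration (equatorial epimer drawn) is erased in step 7.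

Step 7
Reactants: 13 (3R,4aR,8aR)-3-(2-hydroxypropan-2-yl)-5,8a-dimethyl-3,4,4a,7,8,8a-hexahydronaphthalen-2(1H)-one
Product: 15 (4aR,8aR)-5,8a-dimethyl-3-(propan-2-ylidene)-3,4,4a,7,8,8a-hexahydronaphthalen-2(1H)-one, via tertiary mesylate 14 (not isolated)
Conditions: MsCl (2 equiv), Et3N (4 equiv), DMAP (0.1 equiv), CH2Cl2, 0 → 25 °C; then DBU (2 equiv), 25 °C
Reagents that add atoms: none
Why: Mesylation and E1cB elimination give the conjugated tetrasubstituted isopropylidene enone, and DBU equilibrates any isopropenyl isomer into conjugation; the Δ3 alkene is untouched under these non-acidic conditions.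

Step 8
Reactants: 15 (4aR,8aR)-5,8a-dimethyl-3-(propan-2-ylidene)-3,4,4a,7,8,8a-hexahydronaphthalen-2(1H)-one
Product: 16 (4aR,5S,6R,8aR)-5,6-dihydroxy-5,8a-dimethyl-3-(propan-2-ylidene)octahydronaphthalen-2(1H)-one
Conditions: OsO4 (5 mol%), N-methylmorpholine N-oxide (1.5 equiv), acetone/H2O, 25 °C; Na2SO3
Reagents that add atoms: osmium tetroxide O=[Os](=O)(=O)=O; N-methylmorpholine N-oxide C[N+]1([O-])CCOCC1; water O
Why: Upjohn syn-dihydroxylation attacks only the electron-rich trisubstituted Δ3 alkene (the tetrasubstituted enone alkene is inert) from the α face opposite the axial 10β-methyl, setting C3 (R) and C4 (S) together as the cis 3α,4α-diol with the 4-methyl β.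

Step 9
Reactants: 16 (4aR,5S,6R,8aR)-5,6-dihydroxy-5,8a-dimethyl-3-(propan-2-ylidene)octahydronaphthalen-2(1H)-one; 17 angelic acid ((2Z)-2-methylbut-2-enoic acid)
Product: 19 (1S,2R,4aR,8aR)-1-hydroxy-1,4a-dimethyl-6-oxo-7-(propan-2-ylidene)decahydronaphthalen-2-yl (2Z)-2-methylbut-2-enoate, via mixed anhydride 18 (not isolated)
Conditions: 17 (2.5 equiv), 2,4,6-Cl3C6H2COCl (2.5 equiv), Et3N (3 equiv), toluene, 25 °C; then 16, 80 °C (no DMAP)
Reagents that add atoms: none
Why: Yamaguchi-type mixed-anhydride esterification without a nucleophilic catalyst acylates only the secondary 3-OH and avoids Z-to-E isomerisation of the angelate to the tiglate; the tertiary 4-OH does not react.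

Step 10
Reactants: 19 (1S,2R,4aR,8aR)-1-hydroxy-1,4a-dimethyl-6-oxo-7-(propan-2-ylidene)decahydronaphthalen-2-yl (2Z)-2-methylbut-2-enoate
Product: 20 (1S,2R,4aR,8aR)-1-acetoxy-1,4a-dimethyl-6-oxo-7-(propan-2-ylidene)decahydronaphthalen-2-yl (2Z)-2-methylbut-2-enoate
Conditions: Ac2O (6 equiv), DMAP (1 equiv), Et3N (6 equiv), CH2Cl2, 25 → 40 °C
Reagents that add atoms: acetic anhydride CC(=O)OC(C)=O
Why: DMAP-catalysed (Steglich-type) acetylation of the equatorial tertiary 4α-alcohol proceeds with retention at C4 and leaves the enone and the angelate unchanged.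

Step 11
Reactants: 20 (1S,2R,4aR,8aR)-1-acetoxy-1,4a-dimethyl-6-oxo-7-(propan-2-ylidene)decahydronaphthalen-2-yl (2Z)-2-methylbut-2-enoate
Product: 21 (1S,2R,4aR,7S,8aR)-1-acetoxy-7-hydroperoxy-1,4a-dimethyl-6-oxo-7-(prop-1-en-2-yl)decahydronaphthalen-2-yl (2Z)-2-methylbut-2-enoate
Conditions: O2, tetraphenylporphyrin (1 mol%), visible light, CH2Cl2, −20 °C; stop at full conversion, chromatograph cold
Reagents that add atoms: dioxygen O=O
Why: Schenck ene reaction in which singlet oxygen adds to the s-cis tetrasubstituted enone alkene on the less hindered α face and abstracts an isopropylidene methyl hydrogen, placing OOH on C7 (7α, S) and moving the alkene to C11=C12; the competing abstraction of H-6 needs the 6β-axial hydrogen, which is screened by the syn-axial 10-methyl, and the esters and the electron-poor angelate alkene react far more slowly.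

## Compound list

1 | 2-methylcyclopentane-1,3-dione | CC1C(=O)CCC1=O | starting material
2 | ethyl vinyl ketone (pent-1-en-3-one) | C=CC(=O)CC | starting material
3 | 2-methyl-2-(3-oxopentyl)cyclopentane-1,3-dione (achiral triketone) | CCC(=O)CCC1(C)C(=O)CCC1=O | intermediate
4 | (7aS)-4,7a-dimethyl-2,3,7,7a-tetrahydro-1H-indene-1,5(6H)-dione | CC1=C2CCC(=O)[C@@]2(C)CCC1=O | intermediate
5 | (7aR)-4,7a-dimethyl-1-methylidene-1,2,3,6,7,7a-hexahydro-5H-inden-5-one | CC1=C2CCC(=C)[C@@]2(C)CCC1=O | intermediate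
6 | (4aR)-6,6-dimethoxy-1,4a-dimethyl-4,4a,5,6,7,8-hexahydronaphthalen-2(3H)-one | CC1=C2CCC(OC)(OC)C[C@@]2(C)CCC1=O | intermediate
7 | lithium (4aR,8aR)-6,6-dimethoxy-1,4a-dimethyl-3,4,4a,5,6,7,8,8a-octahydronaphthalen-2-olate (trans-fused enolate) | C1C[C@@H]2[C@](C)(CCC(O[Li])=C2C)CC1(OC)OC | intermediate
8 | (4aR,8aR)-6,6-dimethoxy-1,4a-dimethyl-3,4,4a,5,6,7,8,8a-octahydronaphthalen-2-yl trifluoromethanesulfonate | C1C[C@@H]2[C@](C)(CCC(OS(=O)(=O)C(F)(F)F)=C2C)CC1(OC)OC | intermediate
9 | (4aR,8aR)-6,6-dimethoxy-1,4a-dimethyl-3,4,4a,5,6,7,8,8a-octahydronaphthalene | C1C[C@@H]2[C@](C)(CCC=C2C)CC1(OC)OC | intermediate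
10 | (4aR,8aR)-5,8a-dimethyl-3,4,4a,7,8,8a-hexahydronaphthalen-2(1H)-one (trans-fused) | C1C[C@@H]2[C@](C)(CCC=C2C)CC1=O | intermediate
11 | acetone | CC(C)=O | starting material
12 | lithium (4aR,8aR)-5,8a-dimethyl-1,4,4a,7,8,8a-hexahydronaphthalen-2-olate (C7 enolate) | [Li]OC1=CC[C@@H]2[C@](C)(CCC=C2C)C1 | intermediate
13 | (3R,4aR,8aR)-3-(2-hydroxypropan-2-yl)-5,8a-dimethyl-3,4,4a,7,8,8a-hexahydronaphthalen-2(1H)-one | CC(C)(O)[C@H]1C[C@@H]2[C@](C)(CCC=C2C)CC1=O | intermediate
14 | (3R,4aR,8aR)-3-[2-(methanesulfonyloxy)propan-2-yl]-5,8a-dimethyl-3,4,4a,7,8,8a-hexahydronaphthalen-2(1H)-one | CC(C)(OS(C)(=O)=O)[C@H]1C[C@@H]2[C@](C)(CCC=C2C)CC1=O | intermediate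
15 | (4aR,8aR)-5,8a-dimethyl-3-(propan-2-ylidene)-3,4,4a,7,8,8a-hexahydronaphthalen-2(1H)-one | CC(C)=C1C[C@@H]2[C@](C)(CCC=C2C)CC1=O | intermediate
16 | (4aR,5S,6R,8aR)-5,6-dihydroxy-5,8a-dimethyl-3-(propan-2-ylidene)octahydronaphthalen-2(1H)-one (3α,4α-diol) | CC(C)=C1C[C@@H]2[C@](C)(CC[C@@H](O)[C@@]2(C)O)CC1=O | intermediate
17 | angelic acid, (2Z)-2-methylbut-2-enoic acid | C/C=C(/C)C(=O)O | starting material
18 | (2Z)-2-methylbut-2-enoic 2,4,6-trichlorobenzoic anhydride | C/C=C(/C)C(=O)OC(=O)c1c(Cl)cc(Cl)cc1Cl | intermediate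
19 | (1S,2R,4aR,8aR)-1-hydroxy-1,4a-dimethyl-6-oxo-7-(propan-2-ylidene)decahydronaphthalen-2-yl (2Z)-2-methylbut-2-enoate | CC(C)=C1C[C@@H]2[C@](C)(CC[C@@H](OC(=O)/C(C)=C\C)[C@@]2(C)O)CC1=O | intermediate
20 | (1S,2R,4aR,8aR)-1-acetoxy-1,4a-dimethyl-6-oxo-7-(propan-2-ylidene)decahydronaphthalen-2-yl (2Z)-2-methylbut-2-enoate | CC(C)=C1C[C@@H]2[C@](C)(CC[C@@H](OC(=O)/C(C)=C\C)[C@@]2(C)OC(C)=O)CC1=O | intermediate
21 | (1S,2R,4aR,7S,8aR)-1-acetoxy-7-hydroperoxy-1,4a-dimethyl-6-oxo-7-(prop-1-en-2-yl)decahydronaphthalen-2-yl (2Z)-2-methylbut-2-enoate | C=C(C)[C@@]1(OO)C[C@@H]2[C@](C)(CC[C@@H](OC(=O)/C(C)=C\C)[C@@]2(C)OC(C)=O)CC1=O | target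

## Step count and risks

Total steps: 11. Longest linear sequence: 11 (1 + 2 → 21); acetone 11 and angelic acid 17 are bought and enter directly.

Risk 1, the ring expansion (step 3, the proposed new step). It may shift C2 instead of the quaternary C7a, which would put the ketal next to C10. It may also stop at 1,2-dimethoxylation, or the enone may interfere.

Risk 2, the photooxygenation (step 11). β-Face attack would give the 11-hydroperoxy-Δ6 regioisomer or the 7β-epimer, and the allylic hydroperoxide can rearrange on standing. The fallback sets out from 20 and comes back at 21. Soft enolisation (Et3SiOTf, Et3N, CH2Cl2, −78 → 0 °C; γ-deprotonation, because C9 is neopentylic) gives the extended triethylsilyl dienol ether F2. Singlet oxygen then attacks the electron-rich enol-ether carbon C7 from the α face with 1,4-silyl migration (silatropic ene reaction of a silyl enol ether) to give the α-silylperoxy ketone F3. AcOH/THF/H2O removes the silyl group to give 21. Here the regiochemistry is fixed by the enol ether and no longer depends on which allylic hydrogen is abstracted.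

Risk 3, the angeloylation (step 9). The axial 3α-OH beside a tertiary carbinol is hindered, and forcing conditions risk isomerisation to the tiglate. The fallback sets out from 16 and comes back at 19. Esterification of the 3-OH with 2-[bis(2,2,2-trifluoroethoxy)phosphoryl]propanoic acid (N,N'-dicyclohexylcarbodiimide, DMAP, CH2Cl2) gives the phosphonopropanoate ester F1. Still–Gennari olefination with acetaldehyde (KN(SiMe3)2, 18-crown-6, THF, −78 °C) then builds the (Z)-2-methylbut-2-enoate on the substrate and gives 19 directly.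

## Further compounds

F1 | step 9 | (1S,2R,4aR,8aR)-1-hydroxy-1,4a-dimethyl-6-oxo-7-(propan-2-ylidene)decahydronaphthalen-2-yl 2-[bis(2,2,2-trifluoroethoxy)phosphoryl]propanoate (both epimers at the phosphonate carbon) | CC(C)=C1C[C@@H]2[C@](C)(CC[C@@H](OC(=O)C(C)P(=O)(OCC(F)(F)F)OCC(F)(F)F)[C@@]2(C)O)CC1=O
F2 | step 11 | (1S,2R,4aR,8aR)-1-acetoxy-1,4a-dimethyl-7-(prop-1-en-2-yl)-6-(triethylsilyloxy)-1,2,3,4,4a,5,8,8a-octahydronaphthalen-2-yl (2Z)-2-methylbut-2-enoate | C=C(C)C=1C[C@@H]2[C@](C)(CC[C@@H](OC(=O)/C(C)=C\C)[C@@]2(C)OC(C)=O)CC=1O[Si](CC)(CC)CC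
F3 | step 11 | (1S,2R,4aR,7S,8aR)-1-acetoxy-1,4a-dimethyl-6-oxo-7-(prop-1-en-2-yl)-7-(triethylsilylperoxy)decahydronaphthalen-2-yl (2Z)-2-methylbut-2-enoate | C=C(C)[C@@]1(OO[Si](CC)(CC)CC)C[C@@H]2[C@](C)(CC[C@@H](OC(=O)/C(C)=C\C)[C@@]2(C)OC(C)=O)CC1=O
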